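The earlier runs and the new flask were generated by integration for an exercise; scatter was added.

Count what has not reacted. Call x the share of the solid substrate charged that is found in neither adduct, so x counts what is still solid and what has dissolved together.

| setting | spring | summer | flask |
|---|---|---|---|
| solid substrate | 0.050 M | 0.050 M | 0.050 M |
| reagent | 0.67 equiv (fed, over 2.5 min) | 1.5 equiv (fed, over 2.5 min) | 1.00 equiv (fed, over 2.5 min) |
| remark | run made earlier; the fed solution adds 1.0 times the starting volume | run made earlier; the fed solution adds 1.0 times the starting volume | the fed solution adds 1.0 times the starting volume |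
| time |  |  | 2.5 h |

| run | time / h | mono adduct / % | bis adduct / % | solid substrate / % |
|---|---|---|---|---|
| spring | 0.200 | 20.3 | 0.1 | 6.8 |
| spring | 0.333 | 31.1 | 0.9 | 0.4 |
| spring | 0.500 | 38.9 | 1.1 | 0 |
| spring | 0.833 | 48.5 | 1.5 | 0.2 |
| spring | 1.50 | 55.5 | 2.5 | 0.2 |
| spring | 2.50 | 59.9 | 3.1 | 0.3 |
| summer | 0.200 | 41.5 | 1.5 | 0.4 |
| summer | 0.333 | 56.9 | 3.3 | 0.6 |
| summer | 0.500 | 67.1 | 6.0 | 0 |
| summer | 0.833 | 74.1 | 9.5 | 0 |
| summer | 1.50 | 78.1 | 15.5 | 0 |
| summer | 2.50 | 75.5 | 22.4 | 0 |

(each reading ± 0.5 percentage points)

- charges are per starting volume, the dose included; the dosed solution carries all of it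
- as a solid, counted per litre of solution: solid substrate
- the earlier runs were read with a standard deviation of 0.5 percentage points
- at the start none of the solid substrate is in solution

- equivalents of reagent to solid substrate, everything else as given, that leave most mono adduct at 2.5 h
- the amount of mono adduct then, in percent of the solid substrate charged
- the amount of mono adduct with the amounts as given

The ladder runs from fast to slow. The feed ends at 2.5 min, sooner than the solid clears in the spring run, which still reads 6.8 % at 0.200 h and 0.4 % at 0.333 h. Later, the summer run reads 78.1 % of mono adduct at 1.50 h and 75.5 % at 2.50 h, while its bis adduct climbs to 22.4 %.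

If each addition is first order in reagent, c(reagent) cancels from the ratio of the two rates, and time drops out with it. Integrating that ratio in closed form gives the share M of mono adduct as M = (x^κ − x)/(1 − κ). The last summer reading has x = 2.10 %, and expanding x^κ to its square term yields a quadratic in κ. Its smaller root is 0.0927, the selectivity factor, meaning the rate constant of the second addition over that of the first. As a reading, it carries the scatter of x.

The law peaks at M = κ^(κ/(1 − κ)) = 78.4 %, where x = 7.27 %. That peak binds 1.07 equiv of reagent, more than this flask is charged with and less than the summer run. The last summer reading, with x below that value, lies past the peak, so my reckoning puts the best charge above 1.07 equiv and below 1.5 equiv.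

The forecast gave 74.5 % as charged and 78 % at 1.24 equiv, with the words “Consecutive-reaction selectivity gives M = (x^κ − x)/(1 − κ), where x is the unreacted fraction.” The flask gives 75.3 % as charged and 78.4 % at 1.23 equiv.

    starting material + reagent → mono adduct (k = 0.0600 M⁻¹ s⁻¹)
    reagent + mono adduct ⇌ bis adduct (K = 350 M⁻¹, k = 0.00610 M⁻¹ s⁻¹)
    reagent ⇌ dormant form (K = 0.850, k = 0.00560 s⁻¹)
    solid substrate ⇌ starting material, rate k4*(cs4 - [starting material]) while solid is left; crystals form when [starting material] > cs4 (solubility = 19.0 mM, k = 0.0120 s⁻¹)

At 2.50 h this flask holds 16.1 % of starting material and 0 % of solid substrate, with 4.0 % of its reagent left. Put in as x, that amount gives 75.3 % of mono adduct by the law. The neighbour charged with 2.50 equiv keeps 0.0118 % of starting material, for which the law gives 47.6 %, and that flask holds 47.9 %.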